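Time is what you read first: in the cedar run, by 15.0 min, target and starting material together stand at 56.0 %, so the rest has gone somewhere else.

the same everywhere: gas phase 1.3 mM (held)

|  | starting material | remark | time |
|---|---|---|---|
| cedar | 0.0055 M | run made earlier |  |
| ash | 0.087 M | run made earlier |  |
| zeta | 0.010 M |  | 30 min |
| beta | 0.020 M |  | 30 min |
| epsilon | 0.0060 M |  | 30 min |
| eta | 0.0050 M |  | 30 min |
| alpha | 0.030 M |  | 30 min |
| theta | 0.060 M |  | 30 min |

- cedar (time / min: target / %, starting material / %): 4.00: 44, 38; 8.00: 37, 34; 12.0: 37, 33; 15.0: 31, 25
- ash (time / min: target / %, starting material / %): 4.00: 12, 41; 8.00: 12, 11; 12.0: 8, 7; 15.0: 6, 9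

(each reading ± 2 percentage points)

- at the start none of the gas phase is in solution

1. ranking by amount of target, in percent of the starting material charged, from high to low, at 30 min (zeta / beta / epsilon / eta / alpha / theta)
2. the amount of target, in percent of the starting material charged of the flask you put first, at 30 min
3. the amount of target, in percent of the starting material charged of the flask you put last, at 30 min

The six flasks differ in their charge of starting material, with the gas phase held the same, so the charge is what you follow. But no gas is in solution at the start, and the ash run shows a lag: 12 % target beside 41 % starting material at 4.00 min, then 12 % beside 11 % at 8.00 min. From then on the two stay roughly level, so treat them as one pool, a pre-equilibrium with dissolved gas, and reckon the loss of that pool.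

The ash pool at 15.0 min is 15.0 %, less than cedar's, so the loss grows with the charge. Take it as second order: one over the pool, as a fraction of the charge, starts at one and climbs in proportion to charge times time. That proportion is the drain constant, and cedar's last reading gives 9.52 /M/min. Ash's last reading gives about half of that, but I keep cedar, whose charge lies nearer eta's than ash's does, with the target share of the pool in that same cedar reading, 55.4 %.

My reckoning then puts eta's target at 22.8 % and theta's at 3.05 %.

The forecast reads eta > epsilon > zeta > beta > alpha > theta, with 23 % for eta and 5 % for theta, a low above mine, saying “dilute wins, so the order follows rising concentration”.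

The flasks give eta > epsilon > zeta > beta > alpha > theta, with 23.0 % in eta and 3.37 % in theta.

    gas phase ⇌ dissolved gas, rate k1*(csat - [dissolved gas]) (kL = 8.60 /min)
    starting material + dissolved gas ⇌ target (K = 830 /M, k = 1000 /M/min)
    starting material + target → side product (k = 17.0 /M/min)

The nearest times at which eta's target has moved by 5 points are 20.5 min and 44.8 min. Now take a neighbour, the eta flask with 0.0020 M of starting material and the same time. The drain constant and share from cedar give 35.2 % target, and the flask holds 34.5 %, beside 32 % starting material and 33.5 % side product.

All runs come from a simulation on assumed constants; scatter was added.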